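**Retrosynthetic overview**

1. Target 22 ⇐ 8-oxo-Δ2-decalin 18 by trans-diaxial AcO/Br addition across C2=C3, C3–Br reduction, C8 methylenation and ester demethylation.
2. 18 ⇐ alkylidene-hydrindane 17 by an oxidative 1,2-shift of C10 from C8 to C9: the cyclopentane becomes the ring B cyclohexanone and C9 enters with the whole side chain.
3. 17 ⇐ Wittig union of trans-hydrindenone 9 (C1–C8, C10, three methyls) with phosphonium salt 15 (C9, C11–C16; C13 set by copper hydride conjugate reduction).
4. 9 ⇐ ring-closing metathesis (ring A) of 8 ⇐ enantioselective conjugate reverse-prenylation/allylation of 2-methylcyclopent-2-enone 4 (sets C5 and C10).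
5. Ring order: five-membered ring of 4 → ring A by metathesis → ring B by expansion of the five-membered ring.

Assumption: atom labels C1–C20 follow labdane numbering; the target is (13R)-2β-acetoxylabd-8(17)-en-15-oic acid, 22.

**Route**

Step 1
Reactants: 1 1-chloro-3-methylbut-2-ene (prenyl chloride)
Product: 3 trimethyl(3-methylbut-2-en-1-yl)silane, via prenylmagnesium chloride 2 (not isolated)
Conditions: Mg, THF, 0 °C; then Me3SiCl, 0 °C → rt
Reagents that add atoms: chlorotrimethylsilane, C[Si](C)(C)Cl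
Why: Grignard formation followed by silylation at the unhindered primary terminus is the standard allylsilane synthesis and creates no stereocentre.

Step 2
Reactants: 4 2-methylcyclopent-2-en-1-one; 3 trimethyl(3-methylbut-2-en-1-yl)silane; 5 3-bromoprop-1-ene (allyl bromide)
Product: 8 (2S,3S)-2-methyl-3-(2-methylbut-3-en-2-yl)-2-(prop-2-en-1-yl)cyclopentan-1-one, via silyl enol ether 6 (not isolated), via lithium enolate 7 (not isolated)
Conditions: IDPi Brønsted acid HN[P(=NTf)(O2-BINOL-Ar2)]2, Ar = 3,5-(CF3)2C6H3 (2 mol%), toluene, −60 °C; then MeLi, THF, 0 °C; then 5, DMPU, −40 → 0 °C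
Reagents that add atoms: none
Why: Proposed new method: the silylium–IDPi ion pair turns the enone into a siloxyallyl cation held by a confined chiral anion, the prenylsilane attacks C5 through its γ-carbon in an open SE2′ transition state (forming C4–C5 and the gem-dimethyl carbon with catalyst-controlled 5S configuration, the catalyst antipode being chosen accordingly), silyl transfer releases enol ether 6 and the catalyst, and the derived lithium enolate is allylated anti to the bulky C5 substituent to set C10 trans; the closest known reactions are silylium–IDPi Mukaiyama–Michael additions of silyl ketene acetals to enones and enoates, IDPi-catalysed Hosomi–Sakurai allylation of aldehydes and the racemic TiCl4-promoted conjugate prenylation of enones.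

Step 3
Reactants: 8 (2S,3S)-2-methyl-3-(2-methylbut-3-en-2-yl)-2-(prop-2-en-1-yl)cyclopentan-1-one
Product: 9 (3aS,7aS)-4,4,7a-trimethyl-2,3,3a,4,7,7a-hexahydro-1H-inden-1-one
Conditions: second-generation Grubbs catalyst RuCl2(=CHPh)(H2IMes)(PCy3) (3 mol%), CH2Cl2, 40 °C
Reagents that add atoms: none
Why: Ring-closing metathesis of the trans-disposed allyl and vinyl groups closes ring A as a trans-fused cyclohexene with loss of ethene and touches no stereocentre.

Step 4
Reactants: 10 5-chloropent-1-yne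
Product: 12 methyl (2E)-6-chloro-3-methylhex-2-enoate, via alkenylalane 11 (not isolated)
Conditions: Me3Al (2 equiv), Cp2ZrCl2 (20 mol%), CH2Cl2, 0 °C → rt; then ClCO2Me, 0 °C → rt
Reagents that add atoms: trimethylaluminium, C[Al](C)C; methyl chloroformate, COC(=O)Cl
Why: Zirconium-catalysed syn-carboalumination (Negishi) places methyl and aluminium cis, and acylation of the alkenylalane with retention gives the pure (E)-trisubstituted enoate.

Step 5
Reactants: 12 methyl (2E)-6-chloro-3-methylhex-2-enoate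
Product: 13 methyl (3R)-6-chloro-3-methylhexanoate
Conditions: Cu(OAc)2 (2 mol%), (S)-DTBM-SEGPHOS (2.2 mol%), (EtO)2MeSiH, t-BuOH, toluene, 0 °C → rt
Reagents that add atoms: none
Why: Ligand-controlled copper hydride conjugate reduction of the geometrically pure β,β-disubstituted enoate sets C13 as R (ligand antipode chosen accordingly) and leaves the primary chloride untouched.

Step 6
Reactants: 13 methyl (3R)-6-chloro-3-methylhexanoate
Product: 15 [(4R)-6-methoxy-4-methyl-6-oxohexyl]triphenylphosphonium iodide, via alkyl iodide 14 (not isolated)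
Conditions: NaI, PPh3, MeCN, reflux
Reagents that add atoms: triphenylphosphine, c1ccc(cc1)P(c1ccccc1)c1ccccc1; sodium iodide, [Na+].[I-]
Why: Finkelstein exchange followed by SN2 quaternisation of triphenylphosphine gives the Wittig salt without touching C13.

Step 7
Reactants: 15 [(4R)-6-methoxy-4-methyl-6-oxohexyl]triphenylphosphonium iodide; 9 (3aS,7aS)-4,4,7a-trimethyl-2,3,3a,4,7,7a-hexahydro-1H-inden-1-one
Product: 17 methyl (3R,6Z)-3-methyl-6-[(3aS,7aS)-4,4,7a-trimethyl-2,3,3a,4,7,7a-hexahydro-1H-inden-1-ylidene]hexanoate, via phosphorus ylide 16 (not isolated)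
Conditions: NaN(SiMe3)2, THF, 0 °C; then 9, 0 → 60 °C (3 equiv ylide)
Reagents that add atoms: none
Why: Wittig olefination of the hindered cyclopentanone with a non-stabilised ylide parallels the ethylidenation of 17-oxo steroids (Z expected, and the alkene geometry is erased in step 8).

Step 8
Reactants: 17 methyl (3R,6Z)-3-methyl-6-[(3aS,7aS)-4,4,7a-trimethyl-2,3,3a,4,7,7a-hexahydro-1H-inden-1-ylidene]hexanoate
Product: 18 methyl (3R)-3-methyl-5-[(1R,4aS,8aS)-5,5,8a-trimethyl-2-oxo-1,2,3,4,4a,5,8,8a-octahydronaphthalen-1-yl]pentanoate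
Conditions: PhI(OH)OTs (1.05 equiv), 95% aq. MeOH, 0 °C → rt
Reagents that add atoms: [hydroxy(tosyloxy)iodo]benzene, Cc1ccc(cc1)S(=O)(=O)OI(O)c1ccccc1
Why: In this Koser-type oxidative semipinacol ring expansion the trivalent iodine adds to C9 of the more electron-rich trisubstituted alkene, solvent adds to C8, and the quaternary C10 migrates with retention from C8 to C9 as iodobenzene leaves (the same preference as C13 in D-homoannulation of steroids), giving the ring B cyclohexanone whose C9 equilibrates through the enol to the equatorial side chain.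

Step 9
Reactants: 18 methyl (3R)-3-methyl-5-[(1R,4aS,8aS)-5,5,8a-trimethyl-2-oxo-1,2,3,4,4a,5,8,8a-octahydronaphthalen-1-yl]pentanoate
Product: 19 methyl (3R)-5-[(1R,4aR,6S,7S,8aS)-7-acetoxy-6-bromo-5,5,8a-trimethyl-2-oxodecahydronaphthalen-1-yl]-3-methylpentanoate (2β-acetoxy, 3α-bromo)
Conditions: N-bromosuccinimide (1.1 equiv), AcOH, rt, dark
Reagents that add atoms: N-bromosuccinimide, O=C1CCC(=O)N1Br; acetic acid, CC(=O)O
Why: The bromonium ion forms on the α-face away from the two axial methyls and acetic acid opens it trans-diaxially at C2 (Fürst–Plattner rule), which sets the axial 2β-acetate.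

Step 10
Reactants: 19 methyl (3R)-5-[(1R,4aR,6S,7S,8aS)-7-acetoxy-6-bromo-5,5,8a-trimethyl-2-oxodecahydronaphthalen-1-yl]-3-methylpentanoate
Product: 20 methyl (3R)-5-[(1R,4aS,7R,8aS)-7-acetoxy-5,5,8a-trimethyl-2-oxodecahydronaphthalen-1-yl]-3-methylpentanoate
Conditions: Bu3SnH, AIBN (cat.), toluene, 80 °C
Reagents that add atoms: none
Why: Radical-chain hydrodebromination removes the C3 bromine without affecting acetate, ketone or ester.

Step 11
Reactants: 20 methyl (3R)-5-[(1R,4aS,7R,8aS)-7-acetoxy-5,5,8a-trimethyl-2-oxodecahydronaphthalen-1-yl]-3-methylpentanoate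
Product: 21 methyl (3R)-5-[(1S,4aS,7R,8aS)-7-acetoxy-5,5,8a-trimethyl-2-methylidenedecahydronaphthalen-1-yl]-3-methylpentanoate
Conditions: Zn, CH2Br2, TiCl4, THF–CH2Cl2, 0 °C → rt
Reagents that add atoms: dibromomethane, BrCBr
Why: The non-basic Takai–Lombardo methylenation converts the hindered C8 ketone into the exocyclic alkene without epimerising C9 or attacking either ester.

Step 12
Reactants: 21 methyl (3R)-5-[(1S,4aS,7R,8aS)-7-acetoxy-5,5,8a-trimethyl-2-methylidenedecahydronaphthalen-1-yl]-3-methylpentanoate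
Product: 22 (3R)-5-[(1S,4aS,7R,8aS)-7-acetoxy-5,5,8a-trimethyl-2-methylidenedecahydronaphthalen-1-yl]-3-methylpentanoic acid
Conditions: LiI, EtOAc, reflux, dark; then 1 M HCl
Reagents that add atoms: none
Why: SN2 dealkylation of the methyl ester by iodide frees the acid, while the hindered secondary acetate offers no site for iodide attack.

**Compound list**

1 | 1-chloro-3-methylbut-2-ene | CC(C)=CCCl | starting material
2 | (3-methylbut-2-en-1-yl)magnesium chloride | CC(C)=CC[Mg]Cl | intermediate
3 | trimethyl(3-methylbut-2-en-1-yl)silane | CC(C)=CC[Si](C)(C)C | intermediate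
4 | 2-methylcyclopent-2-en-1-one | CC1=CCCC1=O | starting material
5 | 3-bromoprop-1-ene | C=CCBr | starting material
6 | trimethyl{[(3S)-2-methyl-3-(2-methylbut-3-en-2-yl)cyclopent-1-en-1-yl]oxy}silane | C[Si](C)(C)OC1=C(C)[C@H](C(C)(C)C=C)CC1 | intermediate
7 | lithium (3S)-2-methyl-3-(2-methylbut-3-en-2-yl)cyclopent-1-en-1-olate | [Li+].[O-]C1=C(C)[C@H](C(C)(C)C=C)CC1 | intermediate
8 | (2S,3S)-2-methyl-3-(2-methylbut-3-en-2-yl)-2-(prop-2-en-1-yl)cyclopentan-1-one (allyl trans to the tert-alkyl group) | O=C1CC[C@@H](C(C)(C)C=C)[C@]1(C)CC=C | intermediate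
9 | (3aS,7aS)-4,4,7a-trimethyl-2,3,3a,4,7,7a-hexahydro-1H-inden-1-one (trans-fused) | O=C1CC[C@H]2C(C)(C)C=CC[C@]12C | intermediate
10 | 5-chloropent-1-yne | C#CCCCCl | starting material
11 | [(1E)-5-chloro-2-methylpent-1-en-1-yl]dimethylalumane | C[Al](C)/C=C(\C)CCCCl | intermediate
12 | methyl (2E)-6-chloro-3-methylhex-2-enoate | COC(=O)/C=C(\C)CCCCl | intermediate
13 | methyl (3R)-6-chloro-3-methylhexanoate | COC(=O)C[C@H](C)CCCCl | intermediate
14 | methyl (3R)-6-iodo-3-methylhexanoate | COC(=O)C[C@H](C)CCCI | intermediate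
15 | [(4R)-6-methoxy-4-methyl-6-oxohexyl]triphenylphosphonium iodide | COC(=O)C[C@H](C)CCC[P+](c1ccccc1)(c1ccccc1)c1ccccc1.[I-] | intermediate
16 | methyl (3R)-3-methyl-6-(triphenyl-λ5-phosphanylidene)hexanoate | COC(=O)C[C@H](C)CCC=P(c1ccccc1)(c1ccccc1)c1ccccc1 | intermediate
17 | methyl (3R,6Z)-3-methyl-6-[(3aS,7aS)-4,4,7a-trimethyl-2,3,3a,4,7,7a-hexahydro-1H-inden-1-ylidene]hexanoate | COC(=O)C[C@H](C)CC/C=C1/CC[C@H]2C(C)(C)C=CC[C@]12C | intermediate
18 | methyl (3R)-3-methyl-5-[(1R,4aS,8aS)-5,5,8a-trimethyl-2-oxo-1,2,3,4,4a,5,8,8a-octahydronaphthalen-1-yl]pentanoate | O=C1CC[C@H]2C(C)(C)C=CC[C@]2(C)[C@H]1CC[C@@H](C)CC(=O)OC | intermediate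
19 | methyl (3R)-5-[(1R,4aR,6S,7S,8aS)-7-acetoxy-6-bromo-5,5,8a-trimethyl-2-oxodecahydronaphthalen-1-yl]-3-methylpentanoate | O=C1CC[C@H]2C(C)(C)[C@H](Br)[C@@H](OC(C)=O)C[C@]2(C)[C@H]1CC[C@@H](C)CC(=O)OC | intermediate
20 | methyl (3R)-5-[(1R,4aS,7R,8aS)-7-acetoxy-5,5,8a-trimethyl-2-oxodecahydronaphthalen-1-yl]-3-methylpentanoate | O=C1CC[C@H]2C(C)(C)C[C@@H](OC(C)=O)C[C@]2(C)[C@H]1CC[C@@H](C)CC(=O)OC | intermediate
21 | methyl (3R)-5-[(1S,4aS,7R,8aS)-7-acetoxy-5,5,8a-trimethyl-2-methylidenedecahydronaphthalen-1-yl]-3-methylpentanoate | C=C1CC[C@H]2C(C)(C)C[C@@H](OC(C)=O)C[C@]2(C)[C@H]1CC[C@@H](C)CC(=O)OC | intermediate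
22 | (3R)-5-[(1S,4aS,7R,8aS)-7-acetoxy-5,5,8a-trimethyl-2-methylidenedecahydronaphthalen-1-yl]-3-methylpentanoic acid | C=C1CC[C@H]2C(C)(C)C[C@@H](OC(C)=O)C[C@]2(C)[C@H]1CC[C@@H](C)CC(=O)O | target

**Step count**

Total: 12 steps. Longest linear sequence: 9 steps (1 → 2 → 3 → 7 → 8 → 9 → 10 → 11 → 12); steps 4–6 form the side-chain branch.

**Steps most likely to fail**

Step 2 (the proposed new step): the enantioselective conjugate prenylation may give low conversion or low selectivity with the α-methyl enone. Fallback by known chemistry, setting out from 3 and 4: the classical TiCl4-promoted Hosomi–Sakurai addition (CH2Cl2, −78 °C) gives racemic 2-methyl-3-(2-methylbut-3-en-2-yl)cyclopentan-1-one F1. Me3SiCl/NaI/Et3N in MeCN converts it into the more substituted racemic silyl enol ether, trimethyl{[2-methyl-3-(2-methylbut-3-en-2-yl)cyclopent-1-en-1-yl]oxy}silane F2. MeLi and then 5 give racemic trans-2-methyl-3-(2-methylbut-3-en-2-yl)-2-(prop-2-en-1-yl)cyclopentan-1-one F3, which is resolved by preparative chromatography on a chiral stationary phase. The fallback comes back to the route at 8.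

Step 8: the trivalent iodine reagent may attack the ring A alkene, or give simple 1,2-dimethoxylation instead of the shift. Fallback, setting out from 17: N-bromosuccinimide in aqueous 1,2-dimethoxyethane at 0 °C gives the bromohydrin methyl (3R)-6-bromo-6-[(3aS,7aS)-1-hydroxy-4,4,7a-trimethyl-2,3,3a,4,7,7a-hexahydro-1H-inden-1-yl]-3-methylhexanoate F4 (anti adduct; configuration at the two new centres not assigned). AgBF4 in CH2Cl2 then triggers the classical halohydrin semipinacol shift of C10. The fallback comes back to the route at 18.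

Step 7: the ester-bearing ylide may self-condense before it olefinates the hindered ketone. Fallback, setting out from 15: hydrolysis with aqueous HI at reflux gives [(4R)-5-carboxy-4-methylpentyl]triphenylphosphonium iodide F5. Its ester-free dianion ylide (2.2 equiv KOC(CH3)3, THF, reflux) olefinates 9 to give (3R,6Z)-3-methyl-6-[(3aS,7aS)-4,4,7a-trimethyl-2,3,3a,4,7,7a-hexahydro-1H-inden-1-ylidene]hexanoic acid F6. Methylation with Me3SiCHN2 in MeOH–toluene brings the fallback back to the route at 17.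

**Further compounds**

F1 | step 2 | racemic 2-methyl-3-(2-methylbut-3-en-2-yl)cyclopentan-1-one (mixture of C2 epimers) | CC1C(C(C)(C)C=C)CCC1=O
F2 | step 2 | racemic trimethyl{[2-methyl-3-(2-methylbut-3-en-2-yl)cyclopent-1-en-1-yl]oxy}silane | C[Si](C)(C)OC1=C(C)C(C(C)(C)C=C)CC1
F3 | step 2 | racemic trans-2-methyl-3-(2-methylbut-3-en-2-yl)-2-(prop-2-en-1-yl)cyclopentan-1-one (both enantiomers) | O=C1CC[C@@H](C(C)(C)C=C)[C@]1(C)CC=C.O=C1CC[C@H](C(C)(C)C=C)[C@@]1(C)CC=C
F4 | step 8 | methyl (3R)-6-bromo-6-[(3aS,7aS)-1-hydroxy-4,4,7a-trimethyl-2,3,3a,4,7,7a-hexahydro-1H-inden-1-yl]-3-methylhexanoate (anti adduct, two new centres not assigned) | COC(=O)C[C@H](C)CCC(Br)C1(O)CC[C@H]2C(C)(C)C=CC[C@]12C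
F5 | step 7 | [(4R)-5-carboxy-4-methylpentyl]triphenylphosphonium iodide | OC(=O)C[C@H](C)CCC[P+](c1ccccc1)(c1ccccc1)c1ccccc1.[I-]
F6 | step 7 | (3R,6Z)-3-methyl-6-[(3aS,7aS)-4,4,7a-trimethyl-2,3,3a,4,7,7a-hexahydro-1H-inden-1-ylidene]hexanoic acid | OC(=O)C[C@H](C)CC/C=C1/CC[C@H]2C(C)(C)C=CC[C@]12C
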